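**Retrosynthetic overview**
- Gardenin C ⇐ its 3'-bromo analogue: the 3'-OH is made last from C–Br by palladium-catalysed hydroxylation, so bromine serves as an oxidant-proof latent phenol and no protecting groups are used.
- 5-OH ⇐ carbonyl-directed C5–H oxygenation of the 6,7,8-trimethoxyflavone (C5 is the only C–H on ring A).
- Ring C (the only ring formed) ⇐ o-aroyloxyacetophenone by Baker–Venkataraman acyl shift and cyclodehydration (O1–C2).
- o-Aroyloxyacetophenone ⇐ 3,4,5-trimethoxyacetophenone + 3-bromo-4,5-dimethoxybenzoic acid by a new ketone-directed dehydrogenative C–H/O–H coupling (O1–C8a); the two ortho C–H bonds of the ketone are equivalent by symmetry.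
- Order: rings A and B are bought intact, ring C is closed in step 2, and O1, 5-OH and 3'-OH are each installed by a C–O bond-forming step.

Assumption: Gardenin C is achiral (no stereocentre or stereo-axis), so the constitution drawn is the compound to be made; both starting materials are taken as catalogue chemicals.

**Step 1**
Reactants: 1 3,4,5-trimethoxyacetophenone (1.5 equiv); 2 3-bromo-4,5-dimethoxybenzoic acid
Product: 3 6-acetyl-2,3,4-trimethoxyphenyl 3-bromo-4,5-dimethoxybenzoate
Conditions: [RuCl2(p-cymene)]2 (5 mol%), AgSbF6 (20 mol%), (NH4)2S2O8 (2 equiv), ClCH2CH2Cl, 100 °C, 24 h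
Reagents that add atoms: none
Why: Proposed new method: a ketone-directed dehydrogenative C–H/O–H coupling of an aryl ketone with a benzoic acid, in which the cationic divalent ruthenium benzoate formed from the catalyst, AgSbF6 and 2 binds the acetyl oxygen of 1, the bound benzoate acts as internal base for concerted metalation–deprotonation at the ortho C–H (both ortho sites are identical, so there is no regiochemical choice), persulfate oxidises the cyclometalated species to tetravalent ruthenium and C–O reductive elimination releases ester 3, whose new ortho substituent twists the acetyl group and slows a second oxygenation; the closest known reaction types are the ruthenium-catalysed ortho C–H benzoxylation of anilides and benzamides with aromatic acids under these conditions and the ketone-directed ortho C–H trifluoroacetoxylation (hydroxylation) of acetophenones, and to my knowledge their combination (ketone director, benzoic acid as oxygen partner) has not been demonstrated.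

**Step 2**
Reactants: 3 6-acetyl-2,3,4-trimethoxyphenyl 3-bromo-4,5-dimethoxybenzoate
Product: 5 2-(3-bromo-4,5-dimethoxyphenyl)-6,7,8-trimethoxy-4H-chromen-4-one, via β-diketone 4 (not isolated)
Conditions: KOt-Bu (3 equiv), THF, 0 °C to rt, 2 h; then AcOH, H2SO4 (cat.), 100 °C, 1 h (THF distilled off)
Reagents that add atoms: none
Why: Baker–Venkataraman rearrangement (the acetyl enolate attacks the neighbouring ester carbonyl in an intramolecular O-to-C acyl shift to give the o-hydroxy β-diketone 4) followed by acid-catalysed cyclodehydration, in which the freed phenol oxygen closes ring C onto the ring-B carbonyl, the classical flavone synthesis.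

**Step 3**
Reactants: 5 2-(3-bromo-4,5-dimethoxyphenyl)-6,7,8-trimethoxy-4H-chromen-4-one
Product: 7 2-(3-bromo-4,5-dimethoxyphenyl)-5-hydroxy-6,7,8-trimethoxy-4H-chromen-4-one, via aryl trifluoroacetate 6 (not isolated)
Conditions: [RuCl2(p-cymene)]2 (5 mol%), PhI(OCOCF3)2 (1.5 equiv), CF3CO2H/(CF3CO)2O (4:1), 80 °C; then H2O/THF, rt
Reagents that add atoms: [bis(trifluoroacetoxy)iodo]benzene, O=C(OI(OC(=O)C(F)(F)F)c1ccccc1)C(F)(F)F
Why: Carbonyl-directed ruthenium-catalysed C–H oxygenation, a reaction type established for flavone C5–H, in which the C4 ketone delivers divalent ruthenium to the peri C5–H, the trivalent-iodine oxidant induces C–O reductive elimination to trifluoroacetate 6 (masked against over-oxidation until hydrolysed on work-up), and C5 is the only C–H on ring A (ortho to 6-OMe, para to 8-OMe) while ring B is deactivated by bromine and the protonated pyranone.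

**Step 4**
Reactants: 7 2-(3-bromo-4,5-dimethoxyphenyl)-5-hydroxy-6,7,8-trimethoxy-4H-chromen-4-one
Product: 8 Gardenin C, 5-hydroxy-2-(3-hydroxy-4,5-dimethoxyphenyl)-6,7,8-trimethoxy-4H-chromen-4-one
Conditions: Pd2(dba)3 (2 mol%), t-BuBrettPhos (8 mol%), KOH (4 equiv), degassed 1,4-dioxane/H2O (1:1), 80 °C, under argon; then aq. HCl to pH 4
Reagents that add atoms: potassium hydroxide, [K+].[OH-]
Why: Palladium-catalysed hydroxylation of an aryl bromide (Buchwald–Hartwig-type C–O coupling with hydroxide), in which zerovalent palladium inserts into the only C–Br bond, the bulky biaryl phosphine drives C–O reductive elimination from the aryl palladium hydroxide and suppresses diaryl ether formation, and the 5-OH, present as its phenoxide, lowers the electrophilicity of C2 and so shields ring C from hydroxide.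

**Compound list**
1 | 3,4,5-trimethoxyacetophenone [1-(3,4,5-trimethoxyphenyl)ethan-1-one] | CC(=O)c1cc(OC)c(OC)c(OC)c1 | starting material
2 | 3-bromo-4,5-dimethoxybenzoic acid | OC(=O)c1cc(Br)c(OC)c(OC)c1 | starting material
3 | 6-acetyl-2,3,4-trimethoxyphenyl 3-bromo-4,5-dimethoxybenzoate | CC(=O)c1cc(OC)c(OC)c(OC)c1OC(=O)c1cc(Br)c(OC)c(OC)c1 | intermediate
4 | 1-(3-bromo-4,5-dimethoxyphenyl)-3-(2-hydroxy-3,4,5-trimethoxyphenyl)propane-1,3-dione (not isolated) | O=C(CC(=O)c1cc(OC)c(OC)c(OC)c1O)c1cc(Br)c(OC)c(OC)c1 | intermediate
5 | 2-(3-bromo-4,5-dimethoxyphenyl)-6,7,8-trimethoxy-4H-chromen-4-one | COc1cc2c(=O)cc(-c3cc(Br)c(OC)c(OC)c3)oc2c(OC)c1OC | intermediate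
6 | 2-(3-bromo-4,5-dimethoxyphenyl)-6,7,8-trimethoxy-4-oxo-4H-chromen-5-yl trifluoroacetate (not isolated) | COc1c(OC(=O)C(F)(F)F)c2c(=O)cc(-c3cc(Br)c(OC)c(OC)c3)oc2c(OC)c1OC | intermediate
7 | 2-(3-bromo-4,5-dimethoxyphenyl)-5-hydroxy-6,7,8-trimethoxy-4H-chromen-4-one | COc1c(O)c2c(=O)cc(-c3cc(Br)c(OC)c(OC)c3)oc2c(OC)c1OC | intermediate
8 | Gardenin C, 5-hydroxy-2-(3-hydroxy-4,5-dimethoxyphenyl)-6,7,8-trimethoxy-4H-chromen-4-one | COc1cc(-c2cc(=O)c3c(O)c(OC)c(OC)c(OC)c3o2)cc(O)c1OC | target

**Totals**
Total step count: 4. Longest linear sequence: 4 (1 or 2 → 3 → 5 → 7 → 8).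

**Steps most likely to fail, with fallbacks**

Step 1 (the proposed new coupling). The ketone is a weaker director than the carboxylate of 2, so ruthenium may activate the ortho C–H of the acid instead, and some double benzoxylation of 1 is possible. Fallback with known chemistry, setting out from 1: the established palladium-catalysed ketone-directed ortho C–H hydroxylation of acetophenones (Pd(OAc)2, K2S2O8, CF3CO2H/(CF3CO)2O, 50 °C) gives 6-acetyl-2,3,4-trimethoxyphenyl trifluoroacetate F1, which aqueous work-up hydrolyses to 2-hydroxy-3,4,5-trimethoxyacetophenone F2. Steglich esterification of F2 with acid 2 (EDC·HCl, DMAP, CH2Cl2, rt) then gives 3, where the route is rejoined one step longer.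

Step 3 (C5–H oxygenation). The flanking 6-OMe may slow ruthenation, and the electron-rich ring A may be over-oxidised; residual oxidant should be destroyed by a thiosulfate wash before the trifluoroacetate is hydrolysed, because the freed 5-hydroxy-8-methoxy arene is easily oxidised to a quinone. Fallback, setting out from 5: electrophilic bromination with N-bromosuccinimide (MeCN, rt) at C5, the only ring-A C–H and activated ortho/para by the 6- and 8-methoxy groups, gives 5-bromo-2-(3-bromo-4,5-dimethoxyphenyl)-6,7,8-trimethoxy-4H-chromen-4-one F3. Twofold palladium-catalysed hydroxylation of both C–Br bonds under the step 4 conditions (6 equiv KOH) then gives 8 directly, so the route is rejoined at the target with the count still four.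

Step 4 (aryl bromide to phenol). Hot aqueous hydroxide can open ring C; here reclosure on acidification can only return the same flavone because the opened 2,6-dihydroxyaryl ketone is symmetric, but cleavage of the diketone would be a loss. Fallback, setting out from 7: Miyaura borylation (Pd(dppf)Cl2, B2pin2, KOAc, 1,4-dioxane, 90 °C) gives 2-[3,4-dimethoxy-5-(4,4,5,5-tetramethyl-1,3,2-dioxaborolan-2-yl)phenyl]-5-hydroxy-6,7,8-trimethoxy-4H-chromen-4-one F4. Oxidation of F4 with NaBO3·4H2O (THF/H2O, rt) then gives 8, avoiding hot hydroxide at the cost of one extra step.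

**Further compounds**
F1 | step 1 | 6-acetyl-2,3,4-trimethoxyphenyl trifluoroacetate | CC(=O)c1cc(OC)c(OC)c(OC)c1OC(=O)C(F)(F)F
F2 | step 1 | 2-hydroxy-3,4,5-trimethoxyacetophenone | CC(=O)c1cc(OC)c(OC)c(OC)c1O
F3 | step 3 | 5-bromo-2-(3-bromo-4,5-dimethoxyphenyl)-6,7,8-trimethoxy-4H-chromen-4-one | COc1c(Br)c2c(=O)cc(-c3cc(Br)c(OC)c(OC)c3)oc2c(OC)c1OC
F4 | step 4 | 2-[3,4-dimethoxy-5-(4,4,5,5-tetramethyl-1,3,2-dioxaborolan-2-yl)phenyl]-5-hydroxy-6,7,8-trimethoxy-4H-chromen-4-one | COc1c(O)c2c(=O)cc(-c3cc(B4OC(C)(C)C(C)(C)O4)c(OC)c(OC)c3)oc2c(OC)c1OC
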